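Count the radicals the initiator can deliver before reckoning any yield. The flasks differ in one charge, the transfer agent:

| setting | eta | theta | beta | delta | zeta |
|---|---|---|---|---|---|
| starting material | 0.050 M | 0.050 M | 0.050 M | 0.050 M | 0.050 M |
| reagent | 0.125 M | 0.125 M | 0.125 M | 0.125 M | 0.125 M |
| transfer agent | 0.600 mM | 1.20 mM | 2.50 mM | 5.00 mM | 10.0 mM |
| initiator | 4.1 mM | 4.1 mM | 4.1 mM | 4.1 mM | 4.1 mM |
| time | 12 min | 12 min | 12 min | 12 min | 12 min |

    transfer agent + first chain carrier → side product + idle radical (k1 = 1.7 × 10⁶ M⁻¹ s⁻¹)
    2 second chain carrier → ended chains (k2 = 6.5 × 10⁶ M⁻¹ s⁻¹)
    starting material + second chain carrier → by-product + first chain carrier (k3 = 2.2 × 10⁵ M⁻¹ s⁻¹)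
    starting material + target ⇌ idle adduct, settled at all times (K4 = 630 M⁻¹)
    reagent + first chain carrier → target + second chain carrier (k5 = 74000 M⁻¹ s⁻¹)
    initiator → 2 initiating radical (k6 = 0.0017 s⁻¹)
    2 idle radical → ended radicals (k7 = 3.7 × 10⁸ M⁻¹ s⁻¹)
    starting material + initiating radical → capped initiator + first chain carrier (k8 = 1.2 × 10⁶ M⁻¹ s⁻¹)
    target ⇌ isomer of the product (K9 = 1.1, k9 = 0.0028 s⁻¹)

- percentages count the starting material that a species holds: one idle adduct counts as two
- target is meant together with its idle adduct
- a step written with two of one species runs at k times the square of its concentration and takes two of it each time
- in an amount of target, one idle adduct counts as one target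
- "hardly changes" means that all values lie within two and a half points (for a concentration: within two and a half percent of the largest)
- run time (eta): 12 min

* share of target in all that became target or side product or isomer of the product for eta, theta, beta, delta, zeta, in this order
* how that number moves from the first to the last of them (falls, then rises / falls all the way / hardly changes / rises all the way / rises, then falls)

At the charge of starting material, the fast balance keeps 32 idle adduct for each free target. Held this way, target has a forward half-life of 134 min against 4.1 min when free, so isomerisation barely runs while the starting material stands near its charge, since that half-life far exceeds the run. The transfer agent takes first chain carrier from the chain and leaves idle radical. I assume that each radical costs one transfer agent and that the starting material stands until the transfer agent is used up.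

My quantity is the radical budget, the radicals the initiator has made by the end of the run, twice the initiator broken down: 5.79 mM. The time at which the budget so far equals the charge is the induction period.

Now I read the transfer agent column against that budget. Eta, theta and beta hold 0.600 mM, 1.20 mM and 2.50 mM, each below it. Their induction periods are 0.745 min, 1.55 min and 3.57 min. Even beta leaves 8.43 min, longer than the free half-life, so I expect these flasks near the balance share of 47.6%.

Delta holds 5.00 mM, still under the budget, but its induction period of 9.23 min leaves 2.77 min, shorter than the free half-life. I let target, taken as free, relax towards balance over those minutes and count the side product as the whole charge of delta, which gives a share of 62.8%.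

Zeta holds 10.0 mM, above the budget, so the transfer agent outlasts the run. Target then competes with side product, and integrating that competition gives 4.71 mM of target against 5.79 mM of side product, a share of 44.8%. Setting the balance share for eta, 62.8% for delta and 44.8% for zeta side by side, with delta above both, my reckoning says that the share rises, then falls.

The forecast gives 52%, 51.5%, 52.5%, 68% and 43%, with the shape rises, then falls. It stands a little above my balance share for eta and above my figure for delta, saying of delta “leaving little time for isomerisation so the share peaks”.

The simulation gives 49.2%, 49.2%, 50.6%, 68.6% and 43.3%, so the share rises, then falls. In eta, target making has 99.9% of its turnover behind it at 6.00 min, and half of the isomerisation is done by 3.92 min. Free target there has a forward half-life of 4.1 min, and eta ends with target at 49.2% and isomer of the product at 49.6%. Zeta has used 5.80 mM of transfer agent against the budget of 5.79 mM, and 42% of its charge remains.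

The constants were set for the occasion; the result is computed.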